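A flask whose steps are all first order keeps one thing whatever its charge: the share of the charge turned at a given time. That is our zero of the scale.

| flask | substrate | time |
|---|---|---|
| south-west | 0.300 M |  |
| north-west | 0.180 M |  |
| south | 0.450 M |  |
| north | 0.300 M | 100 min |

| south-west run: time / min | south-west run: [target] / M | north-west run: time / min | north-west run: [target] / M | south run: time / min | south run: [target] / M |
|---|---|---|---|---|---|
| 2.1 | 0.0584 | 2.1 | 0.0379 | 2.1 | 0.0871 |
| 4.2 | 0.0999 | 4.2 | 0.0620 | 4.2 | 0.1498 |
| 6.4 | 0.1345 | 6.4 | 0.0818 | 6.4 | 0.1961 |
| 8.5 | 0.1591 | 8.5 | 0.0967 | 8.5 | 0.2210 |
| 11 | 0.1734 | 11 | 0.1081 | 11 | 0.2471 |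
| 13 | 0.1858 | 13 | 0.1169 | 13 | 0.2622 |
| 15 | 0.1874 | 15 | 0.1237 | 15 | 0.2672 |
| 17 | 0.1937 | 17 | 0.1207 | 17 | 0.2720 |

(each reading ± 0.002 M)

1. order of the initial rate in [substrate], near the charge of the south-west run, the rate being that where two percent of its substrate are target (one fixed amount of target, the same in the runs compared)
2. target in the north run at 100 min, as a share of the substrate charged

- Overall: substrate -> target.
- Constant volume, constant temperature.
- An order is taken over about fifteen percent of the charge, up and down.

We read the order in two ways, from the south and north-west runs, whose charges lie on either side of the south-west charge. The ratio of c(target) at 2.1 min gives 0.908, and the ratio at 4.2 min gives 0.963. The gap between them is 0.0546, and the scatter of 0.002 M on the reading 0.0379 M moves the earlier value by 0.0576. So the two agree within the scatter, and we take the order as close to one.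

We carry one number, the share constant κ, the first-order constant that the first south-west reading gives if substrate has no other exit: 0.103 min⁻¹. Between 13 min and 17 min, κ promises 0.0265 M of target, but the south-west run gains 0.00790 M, which is less. If substrate leaves another way and target stays, the share in the south-west run holds near 64.6%. If the whole gap is loss of target, at about 0.0249 min⁻¹, the share reckoned on from the last south-west reading falls to about 8.20%. Our reckoning is that bracket.

The forecast gives 0.93 and 66%, a little higher than the top of our bracket: “Log-conversion flattens faster than a simple exponential, which favours a true stall”.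

    substrate → target (0.08820 min⁻¹)
    2 substrate → side product (0.06120 M⁻¹ min⁻¹)
    target → decomposed product (0.01314 min⁻¹)
    substrate → target (0.02316 min⁻¹)

The north run holds 26.1% of its charge as target at 100 min, and the order is 1.0. The fit with main steps alone gives 75.6% for the same flask. By κ, 100 min is 10.3 lifetimes of substrate, so hardly any of the charge remains as substrate in the north run. In the north-west run, the rate per charge at the fixed amount of target used for the order is 0.106 min⁻¹, beside κ of 0.103 min⁻¹.

The data stem from a simulated flask on assumed constants, and the scatter is random.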